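The L left over after the first seconds counts the Z made: in my reckoning, at 1.00 equiv, each J that ends as Z leaves one L unbound.

    D ⇌ X (K1 = 7.3, k1 = 0.014 s⁻¹)
    J.L ⇌ Q (K2 = 24, k2 = 1.3 s⁻¹)
    J → Z (k3 = 0.36 s⁻¹)
    J + L ⇌ J.L (K4 = 260 L mol⁻¹, k4 = 850 L mol⁻¹ s⁻¹)
    Q → D (k5 = 0.014 s⁻¹)
    J + L ⇌ E (K6 = 220 L mol⁻¹, k6 = 45 L mol⁻¹ s⁻¹)

| setting | red | amber | green |
|---|---|---|---|
| J | 2.0 mM | 2.0 mM | 2.0 mM |
| L | 1.00 equiv | 1.00 equiv | 1.00 equiv |
| time | 40 s | 10 s | 20 s |

- which of these there is most of at the end, counted by the J in it, red (Z / Q / D / X / J)
- which of these there is most of at the end, counted by the J in it, amber (Z / Q / D / X / J)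
- which of these there is most of at the end, counted by the J in it, green (Z / Q / D / X / J)
- amount of the one of these that there is most of at the end, in percent of the J charged, red
- amount of the one of these that there is most of at the end, in percent of the J charged, amber
- amount of the one of these that there is most of at the end, in percent of the J charged, green

First instants. J has two exits. The step to Z has a half-life of 1.9 s, and binding to L as charged has a forward half-life of 0.41 s. But binding is not capture. J.L falls back at 3.27 s⁻¹, faster than it goes on to Q at 1.3 s⁻¹, so the share going on is 28.5%. I set E aside as a side pocket that gives its J back: E returns to J and L at 0.205 s⁻¹, faster than L as charged forms it at 0.0900 s⁻¹.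

My quantity is the capture frequency, the pseudo-first-order rate at which L at its charged level sends J on to Q: the binding rate times that share, 0.484 s⁻¹. Set against 0.36 s⁻¹, it gives Z a first share of 42.7%.

But L falls during the burst, and the L left at its end equals the Z share. So mean L lies halfway between the charge and that share. Putting this back raises the Z share to 51.1%, and one more round gives 49.6%.

The middle. I end the burst at 5.00 s, which is 6.09 times the first half-life of J. In my reckoning Z and the captured part then stand about level, with the captured part at 50.4%.

The end. Q now has two slow exits. It goes to D at 0.014 s⁻¹, and it returns to J through J.L at 0.0388 s⁻¹. With L at about 49.6% of charge, released J goes to Z with a share of 60.0%, and the rest is captured again. So Q falls at 0.0373 s⁻¹, and 62.4% of what it loses becomes Z.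

This gives Z of 55.0% in amber, 63.1% in green and 72.5% in red. Z is my answer in each flask, since in amber, the earliest, it already stands above Q at 41.8%.

The forecast also names Z, at 58% in amber, 65% in green and 72% in red, on the ground that “Q slowly leaks back through J.L to J, feeding more Z”.

The simulation gives Z as the most in each flask: 56.6% in amber, 64.2% in green and 72.2% in red.

Now take green with 4.00 equiv of L. The capture frequency scales to 1.93 s⁻¹. The first Z share is 15.7%, and with mean L put back it is 17.2%. Unbound L then stands near 3.17 times the J charged, so released J reaches Z with a share of only 19.0%. Q then falls at 0.0214 s⁻¹, and 34.5% of its loss becomes Z. My Z is 25.0%. That flask gives Z 25.7% and Q 52.7%.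

(The constants used here belong to no real substance; the rest is arithmetic.)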